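What is left of the protic impurity once the starting material has been turned over, and what does that leftover do to the target?

the same everywhere: starting material 0.30 M; second substrate 0.150 M; protic impurity 0.0150 M; time 6.0 d

| charge | free catalyst |
|---|---|
| south-east | 0.57 mM |
| south | 1.7 mM |

    second substrate + free catalyst ⇌ catalyst intermediate B (K1 = 4.2 /M, k1 = 1100 /M/h)
    starting material + protic impurity → quenched substrate (k2 = 0.80 /M/h)
    catalyst intermediate B → free catalyst + second product (k3 = 5.7 /h)
    starting material + free catalyst ⇌ catalyst intermediate A (K4 = 8.1 /M, k4 = 400 /M/h)
    catalyst intermediate A → free catalyst + target (k5 = 8.3 /h)

1. which of these there is most of at the end, counted by the starting material in it, south-east (catalyst intermediate A / target / starting material)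
2. which of these there is most of at the end, counted by the starting material in it, south (catalyst intermediate A / target / starting material)
3. final amount of the leader among these, as a percentage of the starting material charged, in south-east
4. final amount of the leader among these, as a percentage of the starting material charged, in south

*Follow one molecule of starting material into the catalyst. What are its chances?*

Bound as catalyst intermediate A, it falls back at 49.4 /h and goes on to target at 8.3 /h, so it goes on with chance 0.144. The useful rate constant for starting material is therefore the binding constant times that chance, 57.6 /M/h.

*Then does the impurity simply take its own charge out of the yield?*

Yes, provided it is consumed before the starting material is. One impurity molecule dies at a rate of k2 times the starting material present, so its chance of surviving is exp(−exposure), where the exposure is k2 times the area under the starting-material curve.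

*How do you get that area without a simulation?*

Catalyst intermediate A lives about 0.0120 h, far shorter than the run, so I treat the intermediates as quasi-steady. The Michaelis constants are then 0.144 M for starting material and 0.243 M for second substrate. Integrating, with second substrate held at its charge, gives

exposure = k2·(starting material)/(kap·catalyst) × (1 + (starting material)/(2·kmA) + (second substrate)/kmB).

For south this is 6.52, so the impurity's survival is 0.148%. Its charge is then nearly all used, and I commit to 95.0% target in south.

*South-east has less catalyst. Is the weak spot now time?*

Yes. The same integral gives the time for starting material to fall by a factor of 2, 3 times over, to 12.5% of what the impurity leaves. With second substrate held at its charge, that reckons to 6.47 d in south-east, longer than the 6.0 d allowed. But second substrate is consumed too, so holding it at its charge overstates that time, and I take the mark as reached near the end. So I commit to target leading in south-east, at about 83.1%.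

The forecast, which reasoned that “the two substrates compete for the catalyst”, gave target at 83.5% for south-east, slightly above my figure, and target at 95% for south.

The simulation gives target at 83.5% in south-east, with 11.5% starting material remaining, and target at 95.0% in south.

In south at 0.866 d, catalyst intermediate A fell back 5.9 times faster than it went on. South ended with 0.34% of its impurity, where exposure 6.52 gave 0.148%. A neighbour like south, with 0.075 M of starting material, has exposure 1.15, which gives 31.6% impurity surviving and 86.3% target. Computed, that flask ends with 40% of its impurity and 88.0% target.

Its constants come from no measurement; the run is a simulation.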